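## Retrosynthetic overview

1. Target 20 ⇐ nona-O-benzyl ether 19 ⇐ (double galloylation of 3-OH and 5-OH) tri-O-benzyl-epicatechin 17 ⇐ (loss of CO2 from C2, C2–H set anti to O3) hydroxy acid 16 ⇐ (lactone opening) tricyclic β-lactone 15.
2. Key disconnection C2–C3: 15 ⇐ lactol acid 12 by an enantioselective nucleophile-catalysed aldol-lactonisation cascade that opens the lactol ring, closes ring C through the C2–C3 bond and closes a β-lactone between O3 and the carboxyl carbon on C2.
3. 12 ⇐ phenol 6 + diazo ester 9 (O–H insertion forms O1–C2); 6 ⇐ 2,4,6-trihydroxybenzaldehyde (its formyl carbon becomes C4, a Wittig carbon becomes C3); 9 ⇐ 3,4-dihydroxyphenylacetic acid.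
4. Order of rings: rings A and B are bought; a temporary dihydrofuran ring (O5–C3 acetal, later lactol) is closed in step 4; in step 9 it opens while ring C and the temporary β-lactone close; the β-lactone is opened in step 10 and its carbon leaves as CO2 in step 11.
5. Enabling feature: C2 is flanked by O1 and by C1′ of ring B, so a carboxyl on C2 makes it the acidic α-carbon of an α-aryloxy-arylacetic acid and later leaves from a doubly stabilised C2 radical; C3 bears O3, so it can enter as an aldehyde carbon; that carboxyl carbon and O3 are 1,3-related and lactonise, which makes the aldol irreversible; O5 on ring A, ortho to C4a, masks the C3 aldehyde as a five-membered lactol and is thereby told apart from O1 and O7.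

Key step: step 9

Assumption: one of the pair O-trimethylsilylquinine and O-trimethylsilylquinidine is taken to induce the (3R) configuration; a calibration run settles which. Compounds 6 and 10–12 are stereoisomer mixtures whose stereocentres are all erased in step 9.

## Route

Step 1
Reactants: 1 2,4,6-trihydroxybenzaldehyde
Product: 2 4-(benzyloxy)-2,6-dihydroxybenzaldehyde
Conditions: BnBr (1.05 equiv), K2CO3 (1.0 equiv), DMF, 0 °C → rt
Reagents that add atoms: benzyl bromide, BrCc1ccccc1
Why: Williamson etherification: the 4-OH is the most acidic hydroxyl and the only one not hydrogen-bonded to the formyl group, so one equivalent of base and benzyl bromide should alkylate it selectively; no stereocentre is formed.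

Step 2
Reactants: 2 4-(benzyloxy)-2,6-dihydroxybenzaldehyde
Product: 3 4-(benzyloxy)-2,6-bis(methoxymethoxy)benzaldehyde
Conditions: NaH (2.3 equiv), MOMCl (2.5 equiv), DMF, 0 °C → rt
Reagents that add atoms: chloromethyl methyl ether, COCCl
Why: Williamson-type acetal protection: NaH breaks the two OH···O=C hydrogen bonds and both phenoxides are alkylated, which protects the acidic phenols for the ylide step; no stereocentre is formed.

Step 3
Reactants: 3 4-(benzyloxy)-2,6-bis(methoxymethoxy)benzaldehyde; 4 (methoxymethyl)triphenylphosphonium chloride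
Product: 5 5-(benzyloxy)-2-(2-methoxyethenyl)-1,3-bis(methoxymethoxy)benzene (E/Z mixture)
Conditions: KOtBu, THF, 0 °C → rt
Reagents that add atoms: none
Why: Wittig olefination with the non-stabilised methoxymethylene ylide turns the hindered aryl aldehyde into an enol ether that carries the future C3 at the aldehyde oxidation level; the E/Z ratio is irrelevant because the alkene is consumed in step 4.

Step 4
Reactants: 5 5-(benzyloxy)-2-(2-methoxyethenyl)-1,3-bis(methoxymethoxy)benzene
Product: 6 6-(benzyloxy)-2-methoxy-2,3-dihydro-1-benzofuran-4-ol (racemic)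
Conditions: conc. HCl (cat.), MeOH, 25 °C; then PPTS (cat.), toluene, evaporation of MeOH
Reagents that add atoms: none
Why: Acid-catalysed transacetalisation removes both MOM groups as dimethoxymethane, and protonation of the enol ether at the benzylic carbon gives an oxocarbenium ion at the future C3 that one of the two equivalent phenols captures (5-exo-trig) under thermodynamic control, which masks the aldehyde, ties up the future O5 and leaves the future O1 as the only free phenol; the acetal stereocentre is racemic and is destroyed in step 9.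

Step 5
Reactants: 7 3,4-dihydroxyphenylacetic acid
Product: 8 benzyl [3,4-bis(benzyloxy)phenyl]acetate
Conditions: BnBr (3.3 equiv), K2CO3 (3.5 equiv), DMF, 60 °C
Reagents that add atoms: benzyl bromide, BrCc1ccccc1
Why: Williamson etherification and carboxylate O-alkylation in one operation protect both catechol hydroxyls and the acid as benzyl derivatives; no stereocentre is formed.

Step 6
Reactants: 8 benzyl [3,4-bis(benzyloxy)phenyl]acetate
Product: 9 benzyl [3,4-bis(benzyloxy)phenyl](diazo)acetate
Conditions: 4-acetamidobenzenesulfonyl azide (1.2 equiv), DBU (1.5 equiv), MeCN, 0 °C → rt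
Reagents that add atoms: 4-acetamidobenzenesulfonyl azide, CC(=O)Nc1ccc(cc1)S(=O)(=O)N=[N+]=[N-]
Why: Regitz diazo transfer: DBU deprotonates the benzylic α-carbon of the arylacetate, which attacks the sulfonyl azide to give the donor/acceptor diazo ester; no stereocentre is formed.

Step 7
Reactants: 6 6-(benzyloxy)-2-methoxy-2,3-dihydro-1-benzofuran-4-ol; 9 benzyl [3,4-bis(benzyloxy)phenyl](diazo)acetate
Product: 10 benzyl {[6-(benzyloxy)-2-methoxy-2,3-dihydro-1-benzofuran-4-yl]oxy}[3,4-bis(benzyloxy)phenyl]acetate (mixture of diastereomers)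
Conditions: Rh2(OAc)4 (1 mol%), CH2Cl2, rt, slow addition of 9
Reagents that add atoms: none
Why: Dirhodium-carbenoid O–H insertion into the only free phenol forms the O1–C2 ether bond under neutral conditions that leave the acetal untouched; the new stereocentre (future C2) is formed without control, which is of no consequence because it is erased in step 9.

Step 8
Reactants: 10 benzyl {[6-(benzyloxy)-2-methoxy-2,3-dihydro-1-benzofuran-4-yl]oxy}[3,4-bis(benzyloxy)phenyl]acetate
Product: 12 {[6-(benzyloxy)-2-hydroxy-2,3-dihydro-1-benzofuran-4-yl]oxy}[3,4-bis(benzyloxy)phenyl]acetic acid (lactol acid), via acetal acid 11 (not isolated)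
Conditions: LiOH·H2O (3 equiv), THF/H2O, rt; then 1 M HCl to pH 1, THF/H2O, rt
Reagents that add atoms: lithium hydroxide, [Li+].[OH-]; water, O
Why: Saponification of the benzyl ester followed by aqueous-acid hydrolysis of the cyclic methyl acetal gives the lactol acid, the α-carboxyl group disfavouring ionisation of the O1–C2 bond under the acidic conditions; no defined stereocentre is set.

Step 9
Reactants: 12 {[6-(benzyloxy)-2-hydroxy-2,3-dihydro-1-benzofuran-4-yl]oxy}[3,4-bis(benzyloxy)phenyl]acetic acid
Product: 15 (2S,3R)-7-(benzyloxy)-2-[3,4-bis(benzyloxy)phenyl]-5-hydroxychromane-2-carboxylic acid 3-O-lactone (cis-fused β-lactone), via open-chain hydroxy aldehyde acid 13 (not isolated), via aryl(aryloxy)ketene 14 (not isolated)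
Conditions: O-trimethylsilylquinine or O-trimethylsilylquinidine (10 mol%, the pseudoenantiomer that gives 3R), 2-chloro-1-methylpyridinium iodide (1.5 equiv), i-Pr2NEt (3.5 equiv), MeCN, 25 °C, slow addition of 12 at high dilution
Reagents that add atoms: none
Why: Proposed new method: the pyridinium salt activates the carboxyl group of 12 and the cinchona nucleophile converts it, by way of ketene 14, into a chiral C2 ammonium enolate, while the base opens the lactol to the hydroxy aldehyde 13; the enolate adds to the C3 aldehyde and the C3 alkoxide then expels the catalyst from the acylammonium carbon, so that the aldol addition is made irreversible by lactonisation. The closest known reaction type is the intramolecular nucleophile-catalysed aldol-lactonisation of aldehyde acids and keto acids, including acids whose α-carbon becomes quaternary; not yet shown are a tetrasubstituted α-aryl-α-aryloxy ammonium enolate, an ether oxygen in the tether and a lactol as the aldehyde source. Ring C closes by a 6-(enolexo)-exo-trig aldol addition that forms C2–C3, and the β-lactone closes by a 4-exo-trig acyl substitution of O3 on the carboxyl carbon attached to C2. C3 (R) is set by the chiral ammonium enolate, which selects one face of the aldehyde (catalyst control); C2 (S) follows from C3 because the four-membered ring can only be cis-fused to ring C, and C2 is in any case re-set in step 11. The step needs chemoselectivity for the carboxylate over the free 5-OH and lactol OH, which the lactol resting state (the phenol is masked), the impossibility of a lactone bridging the meta-related O1 and O5 positions and slow addition at high dilution should secure. It also needs the α-CH2 of the aldehyde (C4) to stay out of the reaction, which the far higher acidity of the acylammonium α-CH (C2) under amine base should secure.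

Step 10
Reactants: 15 (2S,3R)-7-(benzyloxy)-2-[3,4-bis(benzyloxy)phenyl]-5-hydroxychromane-2-carboxylic acid 3-O-lactone
Product: 16 (2S,3R)-7-(benzyloxy)-2-[3,4-bis(benzyloxy)phenyl]-3,5-dihydroxychromane-2-carboxylic acid (carboxyl cis to 3-OH)
Conditions: LiOH (2.2 equiv), THF/H2O, 0 °C; then 1 M HCl to pH 3
Reagents that add atoms: lithium hydroxide, [Li+].[OH-]
Why: Hydroxide opens the strained β-lactone by acyl–oxygen cleavage (addition–elimination), so both stereocentres are retained, and retro-aldol cleavage is disfavoured because it would expel a carboxylate dianion enolate.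

Step 11
Reactants: 16 (2S,3R)-7-(benzyloxy)-2-[3,4-bis(benzyloxy)phenyl]-3,5-dihydroxychromane-2-carboxylic acid
Product: 17 (2R,3R)-7-(benzyloxy)-2-[3,4-bis(benzyloxy)phenyl]chromane-3,5-diol (7,3′,4′-tri-O-benzyl-epicatechin)
Conditions: [Ir{dF(CF3)ppy}2(dtbbpy)]PF6 (1 mol%), tert-dodecanethiol (20 mol%), K2HPO4 (1.0 equiv), MeCN/H2O, 450 nm LEDs, rt
Reagents that add atoms: none
Why: Photoredox hydrodecarboxylation: single-electron oxidation of the α-aryloxy carboxylate and loss of CO2 give a planar C2 radical stabilised by O1 and ring B, and hydrogen-atom transfer from the bulky thiol to the face anti to the pseudo-axial 3-hydroxyl group (axial because of allylic-type strain with the coplanar aryl group) should set C2 as R, that is 2,3-cis.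

Step 12
Reactants: 17 (2R,3R)-7-(benzyloxy)-2-[3,4-bis(benzyloxy)phenyl]chromane-3,5-diol; 18 3,4,5-tris(benzyloxy)benzoic acid
Product: 19 (2R,3R)-7-(benzyloxy)-2-[3,4-bis(benzyloxy)phenyl]chromane-3,5-diyl bis[3,4,5-tris(benzyloxy)benzoate]
Conditions: 18 (2.6 equiv), DCC (2.8 equiv), DMAP (0.5 equiv), CH2Cl2, 0 °C → rt
Reagents that add atoms: none
Why: Steglich esterification (carbodiimide activation, acyl transfer by DMAP) acylates the only two free hydroxyls, the 5-phenol and the axial 3-alcohol, without touching any stereocentre.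

Step 13
Reactants: 19 (2R,3R)-7-(benzyloxy)-2-[3,4-bis(benzyloxy)phenyl]chromane-3,5-diyl bis[3,4,5-tris(benzyloxy)benzoate]
Product: 20 epicatechin 3,5-di-O-gallate
Conditions: H2 (1 atm), Pd(OH)2/C, THF/EtOAc, rt
Reagents that add atoms: none
Why: Palladium-catalysed hydrogenolysis cleaves the nine O-benzyl ethers, while the two gallate esters and the cyclic benzylic ether O1–C2 of the flavan, which is much slower to hydrogenolyse, should remain, so both stereocentres are untouched.

## Compound list

1 | 2,4,6-trihydroxybenzaldehyde | O=Cc1c(O)cc(O)cc1O | starting material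
2 | 4-(benzyloxy)-2,6-dihydroxybenzaldehyde | O=Cc1c(O)cc(OCc2ccccc2)cc1O | intermediate
3 | 4-(benzyloxy)-2,6-bis(methoxymethoxy)benzaldehyde | O=Cc1c(OCOC)cc(OCc2ccccc2)cc1OCOC | intermediate
4 | (methoxymethyl)triphenylphosphonium chloride | COC[P+](c1ccccc1)(c1ccccc1)c1ccccc1.[Cl-] | starting material
5 | 5-(benzyloxy)-2-(2-methoxyethenyl)-1,3-bis(methoxymethoxy)benzene (E/Z mixture) | COC=Cc1c(OCOC)cc(OCc2ccccc2)cc1OCOC | intermediate
6 | 6-(benzyloxy)-2-methoxy-2,3-dihydro-1-benzofuran-4-ol (racemic) | COC1Cc2c(O)cc(OCc3ccccc3)cc2O1 | intermediate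
7 | 3,4-dihydroxyphenylacetic acid | OC(=O)Cc1ccc(O)c(O)c1 | starting material
8 | benzyl [3,4-bis(benzyloxy)phenyl]acetate | O=C(Cc1ccc(OCc2ccccc2)c(OCc2ccccc2)c1)OCc1ccccc1 | intermediate
9 | benzyl [3,4-bis(benzyloxy)phenyl](diazo)acetate | [N-]=[N+]=C(C(=O)OCc1ccccc1)c1ccc(OCc2ccccc2)c(OCc2ccccc2)c1 | intermediate
10 | benzyl {[6-(benzyloxy)-2-methoxy-2,3-dihydro-1-benzofuran-4-yl]oxy}[3,4-bis(benzyloxy)phenyl]acetate (diastereomer mixture) | COC1Cc2c(OC(C(=O)OCc3ccccc3)c3ccc(OCc4ccccc4)c(OCc4ccccc4)c3)cc(OCc3ccccc3)cc2O1 | intermediate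
11 | {[6-(benzyloxy)-2-methoxy-2,3-dihydro-1-benzofuran-4-yl]oxy}[3,4-bis(benzyloxy)phenyl]acetic acid (acetal acid, not isolated) | COC1Cc2c(OC(C(=O)O)c3ccc(OCc4ccccc4)c(OCc4ccccc4)c3)cc(OCc3ccccc3)cc2O1 | intermediate
12 | {[6-(benzyloxy)-2-hydroxy-2,3-dihydro-1-benzofuran-4-yl]oxy}[3,4-bis(benzyloxy)phenyl]acetic acid (lactol acid) | OC1Cc2c(OC(C(=O)O)c3ccc(OCc4ccccc4)c(OCc4ccccc4)c3)cc(OCc3ccccc3)cc2O1 | intermediate
13 | [5-(benzyloxy)-3-hydroxy-2-(2-oxoethyl)phenoxy][3,4-bis(benzyloxy)phenyl]acetic acid (open-chain tautomer of 12, not isolated) | O=CCc1c(O)cc(OCc2ccccc2)cc1OC(C(=O)O)c1ccc(OCc2ccccc2)c(OCc2ccccc2)c1 | intermediate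
14 | [3,4-bis(benzyloxy)phenyl][5-(benzyloxy)-3-hydroxy-2-(2-oxoethyl)phenoxy]ketene (not isolated) | O=CCc1c(O)cc(OCc2ccccc2)cc1OC(=C=O)c1ccc(OCc2ccccc2)c(OCc2ccccc2)c1 | intermediate
15 | (2S,3R)-7-(benzyloxy)-2-[3,4-bis(benzyloxy)phenyl]-5-hydroxychromane-2-carboxylic acid 3-O-lactone (oxetan-2-one cis-fused across C2–C3, acyl carbon on C2, ring oxygen on C3) | Oc1cc(OCc2ccccc2)cc2c1C[C@H]1OC(=O)[C@@]1(c1ccc(OCc3ccccc3)c(OCc3ccccc3)c1)O2 | intermediate
16 | (2S,3R)-7-(benzyloxy)-2-[3,4-bis(benzyloxy)phenyl]-3,5-dihydroxychromane-2-carboxylic acid (carboxyl cis to 3-OH) | Oc1cc(OCc2ccccc2)cc2c1C[C@@H](O)[C@@](c1ccc(OCc3ccccc3)c(OCc3ccccc3)c1)(C(=O)O)O2 | intermediate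
17 | (2R,3R)-7-(benzyloxy)-2-[3,4-bis(benzyloxy)phenyl]chromane-3,5-diol (2,3-cis) | Oc1cc(OCc2ccccc2)cc2c1C[C@@H](O)[C@@H](c1ccc(OCc3ccccc3)c(OCc3ccccc3)c1)O2 | intermediate
18 | 3,4,5-tris(benzyloxy)benzoic acid | OC(=O)c1cc(OCc2ccccc2)c(OCc2ccccc2)c(OCc2ccccc2)c1 | starting material
19 | (2R,3R)-7-(benzyloxy)-2-[3,4-bis(benzyloxy)phenyl]chromane-3,5-diyl bis[3,4,5-tris(benzyloxy)benzoate] | O=C(Oc1cc(OCc2ccccc2)cc2c1C[C@@H](OC(=O)c1cc(OCc3ccccc3)c(OCc3ccccc3)c(OCc3ccccc3)c1)[C@@H](c1ccc(OCc3ccccc3)c(OCc3ccccc3)c1)O2)c1cc(OCc2ccccc2)c(OCc2ccccc2)c(OCc2ccccc2)c1 | intermediate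
20 | epicatechin 3,5-di-O-gallate, (2R,3R)-2-(3,4-dihydroxyphenyl)-7-hydroxychromane-3,5-diyl bis(3,4,5-trihydroxybenzoate) | O=C(Oc1cc(O)cc2c1C[C@@H](OC(=O)c1cc(O)c(O)c(O)c1)[C@@H](c1ccc(O)c(O)c1)O2)c1cc(O)c(O)c(O)c1 | target

## Step count and risks

Total step count: 13. Longest linear sequence: 11 steps (steps 1, 2, 3, 4, 7, 8, 9, 10, 11, 12, 13).

Steps most likely to fail:

**Step 9 (Proposed new method).** The activated acid may acylate the free 5-OH or lactol OH of another molecule faster than the tetrasubstituted ammonium enolate closes the six-membered ring, or the chiral nucleophile may discriminate the aldehyde faces poorly. The fallback uses known chemistry only, sets out from 10 and comes back at 19. The acetal of 10 is hydrolysed (1 M HCl, THF/H2O, 25 °C) to the lactol ester benzyl {[6-(benzyloxy)-2-hydroxy-2,3-dihydro-1-benzofuran-4-yl]oxy}[3,4-bis(benzyloxy)phenyl]acetate F1. Cs2CO3 in MeCN opens the lactol and the ester enolate adds to the aldehyde in a classical intramolecular aldol reaction, which should give racemic benzyl 7-(benzyloxy)-2-[3,4-bis(benzyloxy)phenyl]-3,5-dihydroxychromane-2-carboxylate F2 as a diastereomer mixture (C2–C3 closed, stereochemistry irrelevant at this stage). Phenol-selective Steglich esterification with 18 (1.0 equiv, DCC, DMAP cat., 0 °C) should give benzyl 7-(benzyloxy)-2-[3,4-bis(benzyloxy)phenyl]-3-hydroxy-5-{[3,4,5-tris(benzyloxy)benzoyl]oxy}chromane-2-carboxylate F3. Dess–Martin oxidation should give the β-keto ester benzyl 7-(benzyloxy)-2-[3,4-bis(benzyloxy)phenyl]-3-oxo-5-{[3,4,5-tris(benzyloxy)benzoyl]oxy}chromane-2-carboxylate F4. Hydrogenolysis of the benzyl ester alone (H2, Pd/C, 2,2′-bipyridyl to suppress cleavage of the aryl benzyl ethers, EtOAc) and spontaneous decarboxylation should give the flavan-3-one 7-(benzyloxy)-2-[3,4-bis(benzyloxy)phenyl]-3-oxochroman-5-yl 3,4,5-tris(benzyloxy)benzoate F5, whose C2 centre epimerises through the enol. Asymmetric transfer hydrogenation with dynamic kinetic resolution (RuCl(p-cymene)[(S,S)-TsDPEN] or its enantiomer, whichever delivers the 3R alcohol, HCO2H/Et3N) should deliver hydride anti to the C2 aryl group and give the cis alcohol (2R,3R)-7-(benzyloxy)-2-[3,4-bis(benzyloxy)phenyl]-3-hydroxychroman-5-yl 3,4,5-tris(benzyloxy)benzoate F6. A second Steglich esterification with 18 leads to 19.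

**Step 11.** Hydrogen-atom transfer to the planar C2 radical may occur on both faces and give the 2,3-trans epimer alongside 17. The fallback sets out from 17 as obtained (mixed with its C2 epimer) and comes back at 19; it replaces radical control by hydride delivery to a ketone. Phenol-selective Steglich esterification with 18 (1.0 equiv, DCC, DMAP cat., 0 °C) should give (3R)-7-(benzyloxy)-2-[3,4-bis(benzyloxy)phenyl]-3-hydroxychroman-5-yl 3,4,5-tris(benzyloxy)benzoate F7 as both C2 epimers. Dess–Martin oxidation converges both epimers on the ketone F5 described above, and the dynamic kinetic transfer hydrogenation and esterification described there lead through F6 to 19.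

**Step 4.** The cyclic acetal may lose methanol under the acid needed for MOM cleavage and aromatise irreversibly to the benzofuran, or ring closure may stop at the open dimethyl acetal. The fallback sets out from 5 and comes back at 6; it removes the MOM groups at the lactone oxidation level, where aromatisation is impossible, and forms the acetal afterwards under very mild acid. Selective hydrolysis of the enol ether (oxalic acid, THF/H2O, rt) should give [4-(benzyloxy)-2,6-bis(methoxymethoxy)phenyl]acetaldehyde F8. Pinnick oxidation (NaClO2, NaH2PO4, 2-methyl-2-butene, t-BuOH/H2O) should give [4-(benzyloxy)-2,6-bis(methoxymethoxy)phenyl]acetic acid F9. HCl in MeOH at 50 °C followed by TsOH in toluene removes the MOM groups and lactonises to 6-(benzyloxy)-4-hydroxy-1-benzofuran-2(3H)-one F10. DIBAL-H (2.2 equiv, CH2Cl2/THF, −78 °C) should reduce the lactone to the lactol 6-(benzyloxy)-2,3-dihydro-1-benzofuran-2,4-diol F11, and PPTS (cat.) in MeOH at rt converts it into 6.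

Further compounds
F1 | step 9 | benzyl {[6-(benzyloxy)-2-hydroxy-2,3-dihydro-1-benzofuran-4-yl]oxy}[3,4-bis(benzyloxy)phenyl]acetate | OC1Cc2c(OC(C(=O)OCc3ccccc3)c3ccc(OCc4ccccc4)c(OCc4ccccc4)c3)cc(OCc3ccccc3)cc2O1
F2 | step 9 | benzyl 7-(benzyloxy)-2-[3,4-bis(benzyloxy)phenyl]-3,5-dihydroxychromane-2-carboxylate (racemic, diastereomer mixture) | O=C(OCc1ccccc1)C1(c2ccc(OCc3ccccc3)c(OCc3ccccc3)c2)Oc2cc(OCc3ccccc3)cc(O)c2CC1O
F3 | step 9 | benzyl 7-(benzyloxy)-2-[3,4-bis(benzyloxy)phenyl]-3-hydroxy-5-{[3,4,5-tris(benzyloxy)benzoyl]oxy}chromane-2-carboxylate (racemic, diastereomer mixture) | O=C(OCc1ccccc1)C1(c2ccc(OCc3ccccc3)c(OCc3ccccc3)c2)Oc2cc(OCc3ccccc3)cc(OC(=O)c3cc(OCc4ccccc4)c(OCc4ccccc4)c(OCc4ccccc4)c3)c2CC1O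
F4 | step 9 | benzyl 7-(benzyloxy)-2-[3,4-bis(benzyloxy)phenyl]-3-oxo-5-{[3,4,5-tris(benzyloxy)benzoyl]oxy}chromane-2-carboxylate (racemic) | O=C(OCc1ccccc1)C1(c2ccc(OCc3ccccc3)c(OCc3ccccc3)c2)Oc2cc(OCc3ccccc3)cc(OC(=O)c3cc(OCc4ccccc4)c(OCc4ccccc4)c(OCc4ccccc4)c3)c2CC1=O
F5 | step 9 | 7-(benzyloxy)-2-[3,4-bis(benzyloxy)phenyl]-3-oxochroman-5-yl 3,4,5-tris(benzyloxy)benzoate (racemic, C2 labile) | O=C1Cc2c(OC(=O)c3cc(OCc4ccccc4)c(OCc4ccccc4)c(OCc4ccccc4)c3)cc(OCc3ccccc3)cc2OC1c1ccc(OCc2ccccc2)c(OCc2ccccc2)c1
F6 | step 9 | (2R,3R)-7-(benzyloxy)-2-[3,4-bis(benzyloxy)phenyl]-3-hydroxychroman-5-yl 3,4,5-tris(benzyloxy)benzoate | O=C(Oc1cc(OCc2ccccc2)cc2c1C[C@@H](O)[C@@H](c1ccc(OCc3ccccc3)c(OCc3ccccc3)c1)O2)c1cc(OCc2ccccc2)c(OCc2ccccc2)c(OCc2ccccc2)c1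
F7 | step 11 | (3R)-7-(benzyloxy)-2-[3,4-bis(benzyloxy)phenyl]-3-hydroxychroman-5-yl 3,4,5-tris(benzyloxy)benzoate (both C2 epimers) | O=C(Oc1cc(OCc2ccccc2)cc2c1C[C@@H](O)C(c1ccc(OCc3ccccc3)c(OCc3ccccc3)c1)O2)c1cc(OCc2ccccc2)c(OCc2ccccc2)c(OCc2ccccc2)c1
F8 | step 4 | [4-(benzyloxy)-2,6-bis(methoxymethoxy)phenyl]acetaldehyde | O=CCc1c(OCOC)cc(OCc2ccccc2)cc1OCOC
F9 | step 4 | [4-(benzyloxy)-2,6-bis(methoxymethoxy)phenyl]acetic acid | OC(=O)Cc1c(OCOC)cc(OCc2ccccc2)cc1OCOC
F10 | step 4 | 6-(benzyloxy)-4-hydroxy-1-benzofuran-2(3H)-one | O=C1Cc2c(O)cc(OCc3ccccc3)cc2O1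
F11 | step 4 | 6-(benzyloxy)-2,3-dihydro-1-benzofuran-2,4-diol (racemic) | OC1Cc2c(O)cc(OCc3ccccc3)cc2O1
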